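## Retrosynthetic overview

- **Numbering (germacrane):** carbocycle C1–C10. Ring A is the 4,5-dihydrofuran (O, C1, C2, C3, C4). Ring B is the butenolide (O, C6, C7, C11, C12). C13 is CH2OAc, and On means the oxygen on Cn.
- **Feature used:** C2 and C3, the two unsubstituted carbons of ring A, form its only uncrowded bond. C2 adjoins C1, whose other neighbour is quaternary C10, and C3 adjoins quaternary C4. A C2 carbanion and a C3 electrophile therefore each have one possible site, and both quaternary centres can be bought.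
- **Key disconnection:** C2–C3 and O–C1 of ring A, leading back to hydrazone 8 (C10 from (S)-citramalic acid) and epoxide 10 (C4 from (S)-2-methylglycidol).
- **Endgame disconnections:** C11–C13 by Stille hydroxymethylation of C11–Br, kept to the end because a C13 leaving group would be expelled from the butenolide dienolate. C5=C6 by intramolecular vinylogous aldol condensation. C7–C8 by Nozaki–Hiyama–Kishi coupling, which sets C8.
- **Ring order:** ring A (step 9), ring B brought in ready-made (step 12), ten-membered carbocycle last (step 16).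

Key step: step 9

Assumption (handling): every compound holding the C1=C2 enol ether is worked up with NaHCO3 and chromatographed on Et3N-washed silica, because a free O8 or O5 hydroxyl can add to C1 under acid.

Assumption (ligand): the oxazoline–sulfonamide ligand of step 12 is used in the enantiomeric form that sends the alkenyl group to the Si face of C8; both forms derive from the two valinols.

## Route

Step 1
Reactants: 1 (S)-citramalic acid
Product: 2 2-[(4S)-2,2,4-trimethyl-5-oxo-1,3-dioxolan-4-yl]acetic acid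
Conditions: Me2C(OMe)2, p-TsOH·H2O (cat.), CH2Cl2, rt
Reagents that add atoms: 2,2-dimethoxypropane, COC(C)(C)OC
Why: Acid-catalysed acetalisation (1,3-dioxolan-4-one formation) should tie up only the tertiary hydroxyl and the adjacent C1 carboxyl, the one pair that closes a five-membered ring, so the C8 carboxyl stays free and C10 is untouched.

Step 2
Reactants: 2 2-[(4S)-2,2,4-trimethyl-5-oxo-1,3-dioxolan-4-yl]acetic acid
Product: 3 (5S)-5-(2-hydroxyethyl)-2,2,5-trimethyl-1,3-dioxolan-4-one
Conditions: BH3·THF, THF, 0 °C → rt; MeOH quench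
Reagents that add atoms: none
Why: Chemoselective borane reduction, in which BH3 reduces the free carboxylic acid much faster than the ester-type dioxolanone carbonyl and so brings C8 to the alcohol level.

Step 3
Reactants: 3 (5S)-5-(2-hydroxyethyl)-2,2,5-trimethyl-1,3-dioxolan-4-one
Product: 4 (5S)-5-[2-(benzyloxy)ethyl]-2,2,5-trimethyl-1,3-dioxolan-4-one
Conditions: BnBr, Ag2O, 4 Å MS, CH2Cl2, rt, dark
Reagents that add atoms: benzyl bromide, BrCc1ccccc1
Why: Silver-oxide-promoted Williamson benzylation runs without free alkoxide or acid, so the hydroxyl should be etherified before it can attack the dioxolanone carbonyl and lactonise.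

Step 4
Reactants: 4 (5S)-5-[2-(benzyloxy)ethyl]-2,2,5-trimethyl-1,3-dioxolan-4-one
Product: 5 (2S)-4-(benzyloxy)-2-hydroxy-N-methoxy-N,2-dimethylbutanamide
Conditions: MeNH(OMe)·HCl, i-PrMgCl, THF, −20 → 0 °C; aq. NH4Cl
Reagents that add atoms: N,O-dimethylhydroxylamine hydrochloride, CNOC.Cl
Why: Weinreb aminolysis, in which the magnesium amide made from the hydrochloride and i-PrMgCl attacks the activated dioxolanone carbonyl C1, the ring opens, acetone is lost and the tertiary hydroxyl is freed in the same operation.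

Step 5
Reactants: 5 (2S)-4-(benzyloxy)-2-hydroxy-N-methoxy-N,2-dimethylbutanamide
Product: 6 (2S)-4-(benzyloxy)-N-methoxy-N,2-dimethyl-2-(triethylsilyloxy)butanamide
Conditions: Et3SiOTf, 2,6-lutidine, CH2Cl2, 0 °C
Reagents that add atoms: triethylsilyl triflate, CC[Si](CC)(CC)OS(=O)(=O)C(F)(F)F
Why: Silyl triflate silylation with a hindered pyridine base is the standard way to cap a tertiary alcohol, and the triethylsilyl ether should withstand LiN(i-Pr)2, oxalic acid and Na/NH3 yet fall to buffered fluoride in step 14.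

Step 6
Reactants: 6 (2S)-4-(benzyloxy)-N-methoxy-N,2-dimethyl-2-(triethylsilyloxy)butanamide
Product: 7 (3S)-5-(benzyloxy)-3-methyl-3-(triethylsilyloxy)pentan-2-one
Conditions: MeMgBr, THF, 0 °C → rt
Reagents that add atoms: methylmagnesium bromide, C[Mg]Br
Why: Weinreb ketone synthesis, in which the chelated adduct holds until the quench, so exactly one methyl group (C2) is added and no tertiary alcohol forms.

Step 7
Reactants: 7 (3S)-5-(benzyloxy)-3-methyl-3-(triethylsilyloxy)pentan-2-one
Product: 8 (E)-N,N-dimethylhydrazone of (3S)-5-(benzyloxy)-3-methyl-3-(triethylsilyloxy)pentan-2-one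
Conditions: Me2NNH2 (excess), AcOH (cat.), 4 Å MS, EtOH, 70 °C, sealed tube
Reagents that add atoms: N,N-dimethylhydrazine, CN(C)N
Why: Hydrazone condensation driven by excess reagent and sieves, in which the NMe2 group should settle anti to quaternary C10 (E) and C2 is left as the only carbon with α-hydrogens.

Step 8
Reactants: 9 (S)-2-methylglycidol
Product: 10 tert-butyldimethyl{[(2R)-2-methyloxiran-2-yl]methoxy}silane
Conditions: TBSCl, imidazole, CH2Cl2, 0 °C → rt
Reagents that add atoms: tert-butyldimethylsilyl chloride, CC(C)(C)[Si](C)(C)Cl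
Why: Imidazole-mediated silylation of the primary alcohol leaves the epoxide and C4 alone (S becomes R only through the priority rules), and an all-alkyl silyl group is taken because arylsilanes would not survive Na/NH3 in step 10.

Step 9
Reactants: 8 (E)-N,N-dimethylhydrazone of (3S)-5-(benzyloxy)-3-methyl-3-(triethylsilyloxy)pentan-2-one; 10 tert-butyldimethyl{[(2R)-2-methyloxiran-2-yl]methoxy}silane
Product: 15 (2R)-5-[(2S)-4-(benzyloxy)-2-(triethylsilyloxy)butan-2-yl]-2-[(tert-butyldimethylsilyloxy)methyl]-2-methyl-2,3-dihydrofuran, via lithium aza-enolate 11 (not isolated), via hydroxy hydrazone 12 (not isolated), via hydroxy ketone 13 (not isolated), via cyclic hemiketal 14 (not isolated)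
Conditions: LiN(i-Pr)2 (commercial solution), THF, 0 °C; 10, 0 °C → rt; H2O; sat. aq. (CO2H)2/Et2O, rt; dried organic phase: PPTS (cat.), 4 Å MS, benzene, 60 °C; Et3N
Reagents that add atoms: none
Why: LiN(i-Pr)2 removes a proton from C2, the only α-carbon that bears hydrogen, and aza-enolate 11 opens epoxide 10 by SN2 attack at methylene C3, so C2–C3 forms while the C4–O bond and its configuration stay untouched (12). The closest known reaction type is alkylation of lithiated N,N-dimethylhydrazones by terminal epoxides, followed by acid-catalysed cyclodehydration of a γ-hydroxy ketone to a 4,5-dihydrofuran. Aqueous oxalic acid cleaves the hydrazone to 13, and the C4 hydroxyl adds to C1 in a 5-exo-trig closure to give 14, which forms O–C1 and ring A. PPTS over molecular sieves then removes water, and since the departing proton can come only from C2, C1=C2 should be the sole enol ether. No lasting stereocentre is created, because C4 and C10 arrive unchanged from 10 and 8 and the hemiketal centre at C1 is erased. Only regioselectivity is needed, secured by quaternary C10 (site of deprotonation, direction of dehydration) and quaternary C4 (attack at C3), while the plain benzyl ether on O8 is chosen because it cannot leave as a stabilised cation and so should not drain into a C1 spiroketal.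

Step 10
Reactants: 15 (2R)-5-[(2S)-4-(benzyloxy)-2-(triethylsilyloxy)butan-2-yl]-2-[(tert-butyldimethylsilyloxy)methyl]-2-methyl-2,3-dihydrofuran
Product: 16 (3S)-3-{(5R)-5-[(tert-butyldimethylsilyloxy)methyl]-5-methyl-4,5-dihydrofuran-2-yl}-3-(triethylsilyloxy)butan-1-ol
Conditions: Na, NH3(l)/THF, −78 °C; solid NH4Cl
Reagents that add atoms: none
Why: Dissolving-metal (Birch-type) cleavage of the benzyl ether sends electrons only into the arene, leaves the isolated enol ether and the alkylsilyl ethers alone, and its basic medium keeps the freed O8 hydroxyl from adding to C1, which an oxidative benzyl-type cleavage with its acidic by-product would invite.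

Step 11
Reactants: 16 (3S)-3-{(5R)-5-[(tert-butyldimethylsilyloxy)methyl]-5-methyl-4,5-dihydrofuran-2-yl}-3-(triethylsilyloxy)butan-1-ol
Product: 17 (3S)-3-{(5R)-5-[(tert-butyldimethylsilyloxy)methyl]-5-methyl-4,5-dihydrofuran-2-yl}-3-(triethylsilyloxy)butanal
Conditions: Dess–Martin periodinane, pyridine, CH2Cl2, 0 °C
Reagents that add atoms: none
Why: Dess–Martin oxidation tolerates vinyl ethers and silyl ethers, and the pyridine buffer takes up the acetic acid that could otherwise trigger spiroketalisation or β-elimination of the O10 silyl ether.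

Step 12
Reactants: 17 (3S)-3-{(5R)-5-[(tert-butyldimethylsilyloxy)methyl]-5-methyl-4,5-dihydrofuran-2-yl}-3-(triethylsilyloxy)butanal; 18 3,4-dibromofuran-2(5H)-one
Product: 20 3-bromo-4-[(1R,3S)-1-hydroxy-3-{(5R)-5-[(tert-butyldimethylsilyloxy)methyl]-5-methyl-4,5-dihydrofuran-2-yl}-3-(triethylsilyloxy)butyl]furan-2(5H)-one, via alkenylchromium species 19 (not isolated)
Conditions: CrCl2, chiral N-[2-(4-isopropyl-4,5-dihydrooxazol-2-yl)-6-methylphenyl]methanesulfonamide and Et3N (premixed), NiCl2 (cat.), 18 (excess), THF, rt; aq. NaHCO3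
Reagents that add atoms: none
Why: Nozaki–Hiyama–Kishi coupling, in which zerovalent nickel should insert into the more electron-poor β C–Br bond (C7, the site where this dibromide also cross-couples first), transmetalation to trivalent chromium gives 19, which tolerates lactone, silyl ethers and enol ether, and the chiral sulfonamide on chromium directs addition to the Si face of the aldehyde so that 8R is set by reagent control.

Step 13
Reactants: 20 3-bromo-4-[(1R,3S)-1-hydroxy-3-{(5R)-5-[(tert-butyldimethylsilyloxy)methyl]-5-methyl-4,5-dihydrofuran-2-yl}-3-(triethylsilyloxy)butyl]furan-2(5H)-one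
Product: 21 (1R,3S)-1-(4-bromo-5-oxo-2,5-dihydrofuran-3-yl)-3-{(5R)-5-[(tert-butyldimethylsilyloxy)methyl]-5-methyl-4,5-dihydrofuran-2-yl}-3-(triethylsilyloxy)butyl methacrylate
Conditions: methacrylic anhydride, pyridine, DMAP (cat.), CH2Cl2, 0 °C → rt
Reagents that add atoms: methacrylic anhydride, C=C(C)C(=O)OC(=O)C(C)=C
Why: DMAP-catalysed acylation proceeds with retention at C8, installs the final O8 ester at once and removes the free O8 hydroxyl, the group most prone to add to C1.

Step 14
Reactants: 21 (1R,3S)-1-(4-bromo-5-oxo-2,5-dihydrofuran-3-yl)-3-{(5R)-5-[(tert-butyldimethylsilyloxy)methyl]-5-methyl-4,5-dihydrofuran-2-yl}-3-(triethylsilyloxy)butyl methacrylate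
Product: 22 (1R,3S)-1-(4-bromo-5-oxo-2,5-dihydrofuran-3-yl)-3-hydroxy-3-[(5R)-5-(hydroxymethyl)-5-methyl-4,5-dihydrofuran-2-yl]butyl methacrylate
Conditions: Bu4NF/AcOH (1:1, excess), THF, 0 °C → rt
Reagents that add atoms: none
Why: Fluoride desilylation buffered with acetic acid removes both silyl ethers on purpose, so no selectivity between the primary and the tertiary silyl ether is called for, and the near-neutral medium should spare enol ether, methacrylate and bromobutenolide.

Step 15
Reactants: 22 (1R,3S)-1-(4-bromo-5-oxo-2,5-dihydrofuran-3-yl)-3-hydroxy-3-[(5R)-5-(hydroxymethyl)-5-methyl-4,5-dihydrofuran-2-yl]butyl methacrylate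
Product: 23 (1R,3S)-1-(4-bromo-5-oxo-2,5-dihydrofuran-3-yl)-3-[(5R)-5-formyl-5-methyl-4,5-dihydrofuran-2-yl]-3-hydroxybutyl methacrylate
Conditions: Dess–Martin periodinane, pyridine, CH2Cl2, 0 °C
Reagents that add atoms: none
Why: Dess–Martin oxidation can act only on the primary O5 carbinol because O10 is tertiary, and the resulting C5 aldehyde has no α-hydrogen (C4 quaternary), so it can neither enolise nor epimerise.

Step 16
Reactants: 23 (1R,3S)-1-(4-bromo-5-oxo-2,5-dihydrofuran-3-yl)-3-[(5R)-5-formyl-5-methyl-4,5-dihydrofuran-2-yl]-3-hydroxybutyl methacrylate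
Product: 27 (4R,5E,8R,10S)-11-bromo-1,4-epoxy-10-hydroxy-8-methacryloyloxy-13-norgermacra-1,5,7(11)-trien-12,6-olide, via silyloxyfuran aldehyde 24 (not isolated), via macrocyclic aldol bis(silyl ether) 25 (not isolated), via C10 trimethylsilyl ether 26 (not isolated)
Conditions: Me3SiOTf, i-Pr2NEt, CH2Cl2 (0.001 M), −78 → 0 °C; DBU, 0 °C → rt; aq. NaHCO3; crude: Bu4NF/AcOH (1:1), THF, 0 °C
Reagents that add atoms: none
Why: Silylative intramolecular vinylogous Mukaiyama aldol addition followed by E1cB elimination, in which Me3SiOTf/i-Pr2NEt masks O10 and turns the bromobutenolide into silyloxyfuran 24, C6 (its γ-carbon, C11 being blocked by bromine) adds to the activated non-enolisable C5 aldehyde under high dilution to give 25, DBU expels silanolate from C5 with the short C8–C9–C10–C1 tether holding C4 on the C7 side so that the ring-cis (5E) alkene 26 should result, and buffered fluoride frees the tertiary O10.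

Step 17
Reactants: 27 (4R,5E,8R,10S)-11-bromo-1,4-epoxy-10-hydroxy-8-methacryloyloxy-13-norgermacra-1,5,7(11)-trien-12,6-olide
Product: 28 (4R,5E,8R,10S)-1,4-epoxy-10,13-dihydroxy-8-methacryloyloxygermacra-1,5,7(11)-trien-12,6-olide
Conditions: Bu3SnCH2OH, Pd(PPh3)4 (cat.), BHT, 1,4-dioxane, 80 °C
Reagents that add atoms: (tributylstannyl)methanol, CCCC[Sn](CCCC)(CCCC)CO
Why: Stille hydroxymethylation, in which zerovalent palladium inserts into the activated α-bromo enoate bond C11–Br and tin transfers the CH2OH group under neutral conditions, so C13 and its oxygen enter only after all carbanion chemistry at C6 is over.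

Step 18
Reactants: 28 (4R,5E,8R,10S)-1,4-epoxy-10,13-dihydroxy-8-methacryloyloxygermacra-1,5,7(11)-trien-12,6-olide
Product: 29 CNP0394509.1, (4R,5E,8R,10S)-13-acetoxy-1,4-epoxy-10-hydroxy-8-methacryloyloxygermacra-1,5,7(11)-trien-12,6-olide
Conditions: Ac2O, pyridine, CH2Cl2, 0 °C
Reagents that add atoms: acetic anhydride, CC(=O)OC(C)=O
Why: Selective acetylation, in which the primary allylic O13 hydroxyl reacts under mild pyridine catalysis while the tertiary O10 hydroxyl stays free, so the route ends on a mild acylation and not on a deprotection.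

## Compound list

1 | (S)-citramalic acid | OC(=O)C[C@](C)(O)C(=O)O | starting material
2 | 2-[(4S)-2,2,4-trimethyl-5-oxo-1,3-dioxolan-4-yl]acetic acid | OC(=O)C[C@]1(C)OC(C)(C)OC1=O | intermediate
3 | (5S)-5-(2-hydroxyethyl)-2,2,5-trimethyl-1,3-dioxolan-4-one | OCC[C@]1(C)OC(C)(C)OC1=O | intermediate
4 | (5S)-5-[2-(benzyloxy)ethyl]-2,2,5-trimethyl-1,3-dioxolan-4-one | C(c1ccccc1)OCC[C@]2(C)OC(C)(C)OC2=O | intermediate
5 | (2S)-4-(benzyloxy)-2-hydroxy-N-methoxy-N,2-dimethylbutanamide | CON(C)C(=O)[C@@](C)(O)CCOCc1ccccc1 | intermediate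
6 | (2S)-4-(benzyloxy)-N-methoxy-N,2-dimethyl-2-(triethylsilyloxy)butanamide | CON(C)C(=O)[C@@](C)(O[Si](CC)(CC)CC)CCOCc1ccccc1 | intermediate
7 | (3S)-5-(benzyloxy)-3-methyl-3-(triethylsilyloxy)pentan-2-one | CC(=O)[C@@](C)(O[Si](CC)(CC)CC)CCOCc1ccccc1 | intermediate
8 | (E)-N,N-dimethylhydrazone of 7 (C1, C2, C8–C10) | CN(C)/N=C(\C)[C@@](C)(O[Si](CC)(CC)CC)CCOCc1ccccc1 | intermediate
9 | (S)-2-methylglycidol | C[C@]1(CO)CO1 | starting material
10 | tert-butyldimethyl{[(2R)-2-methyloxiran-2-yl]methoxy}silane (C3–C5) | C[C@]1(CO[Si](C)(C)C(C)(C)C)CO1 | intermediate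
11 | lithium aza-enolate of 8 | C=C(N([Li])N(C)C)[C@@](C)(O[Si](CC)(CC)CC)CCOCc1ccccc1 | intermediate
12 | γ-hydroxy hydrazone (C2–C3 joined, 4R,10S) | CN(C)/N=C(\CC[C@@](C)(O)CO[Si](C)(C)C(C)(C)C)[C@@](C)(O[Si](CC)(CC)CC)CCOCc1ccccc1 | intermediate
13 | γ-hydroxy ketone (4R,10S) | O=C(CC[C@@](C)(O)CO[Si](C)(C)C(C)(C)C)[C@@](C)(O[Si](CC)(CC)CC)CCOCc1ccccc1 | intermediate
14 | cyclic hemiketal (C1 epimers) | OC1(CC[C@](C)(CO[Si](C)(C)C(C)(C)C)O1)[C@@](C)(O[Si](CC)(CC)CC)CCOCc2ccccc2 | intermediate
15 | dihydrofuran, O8 benzyl, O5 TBS, O10 TES (4R,10S) | C(c1ccccc1)OCC[C@](C)(O[Si](CC)(CC)CC)C2=CC[C@](C)(CO[Si](C)(C)C(C)(C)C)O2 | intermediate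
16 | C8 primary alcohol (4R,10S) | OCC[C@](C)(O[Si](CC)(CC)CC)C1=CC[C@](C)(CO[Si](C)(C)C(C)(C)C)O1 | intermediate
17 | C8 aldehyde (4R,10S) | O=CC[C@](C)(O[Si](CC)(CC)CC)C1=CC[C@](C)(CO[Si](C)(C)C(C)(C)C)O1 | intermediate
18 | 3,4-dibromofuran-2(5H)-one | O=C1OCC(Br)=C1Br | starting material
19 | (4-bromo-5-oxo-2,5-dihydrofuran-3-yl)chromium dichloride (ancillary ligand omitted) | O=C1OCC([Cr](Cl)Cl)=C1Br | intermediate
20 | C8 carbinol (4R,8R,10S) | O[C@H](C[C@](C)(O[Si](CC)(CC)CC)C1=CC[C@](C)(CO[Si](C)(C)C(C)(C)C)O1)C2=C(Br)C(=O)OC2 | intermediate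
21 | O8 methacrylate (4R,8R,10S) | C=C(C)C(=O)O[C@H](C[C@](C)(O[Si](CC)(CC)CC)C1=CC[C@](C)(CO[Si](C)(C)C(C)(C)C)O1)C2=C(Br)C(=O)OC2 | intermediate
22 | O5,O10 diol (4R,8R,10S) | C=C(C)C(=O)O[C@H](C[C@](C)(O)C1=CC[C@](C)(CO)O1)C2=C(Br)C(=O)OC2 | intermediate
23 | C5 aldehyde (4R,8R,10S) | C=C(C)C(=O)O[C@H](C[C@](C)(O)C1=CC[C@](C)(C=O)O1)C2=C(Br)C(=O)OC2 | intermediate
24 | 3-bromo-2-(trimethylsilyloxy)furan aldehyde, O10 TMS | C=C(C)C(=O)O[C@H](C[C@](C)(O[Si](C)(C)C)C1=CC[C@](C)(C=O)O1)c2coc(O[Si](C)(C)C)c2Br | intermediate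
25 | macrocyclic aldol adduct, O5 and O10 TMS (C5, C6 epimers) | C=C(C)C(=O)O[C@@H]1C[C@](C)(O[Si](C)(C)C)C2=CC[C@](C)(C(O[Si](C)(C)C)C3OC(=O)C(Br)=C31)O2 | intermediate
26 | macrocyclic (5E)-ylidene bromobutenolide, O10 TMS | C=C(C)C(=O)O[C@@H]1C[C@](C)(O[Si](C)(C)C)C2=CC[C@](C)(/C=C3/OC(=O)C(Br)=C31)O2 | intermediate
27 | macrocyclic (5E)-ylidene bromobutenolide, O10 free | C=C(C)C(=O)O[C@@H]1C[C@](C)(O)C2=CC[C@](C)(/C=C3/OC(=O)C(Br)=C31)O2 | intermediate
28 | 13-hydroxy compound (deacetyl target) | C=C(C)C(=O)O[C@@H]1C[C@](C)(O)C2=CC[C@](C)(/C=C3/OC(=O)C(CO)=C31)O2 | intermediate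
29 | CNP0394509.1 | C=C(C)C(=O)O[C@@H]1C[C@](C)(O)C2=CC[C@](C)(/C=C3/OC(=O)C(COC(C)=O)=C31)O2 | target

## Step count

- Total step count: 18.
- Longest linear sequence: 17 steps (steps 1–7 and 9–18, from (S)-citramalic acid).

## Steps most likely to fail

**1. Step 16.**
- What may go wrong: closure of the ten-membered ring may be slower than intermolecular aldol oligomerisation or decay of the silyloxyfuran. The alkene geometry may not be held fully by the tether.
- Fallback: an irreversible intramolecular olefination, setting out from 17 and returning at 27.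
  - Commercial mucobromic acid is converted with SOCl2/DMF (cat.) into 3,4-dibromo-5-chlorofuran-2(5H)-one F1.
  - Michaelis–Arbuzov reaction with P(OEt)3 then gives diethyl (3,4-dibromo-5-oxo-2,5-dihydrofuran-2-yl)phosphonate F2.
  - This phosphonate replaces 18 in the coupling with 17 under the conditions of step 12 and gives the C6-phosphonate carbinol F3.
  - The operations of steps 13 to 15 lead on to the C6-phosphonate methacrylate F4, the C6-phosphonate diol F5 and the C6-phosphonate C5 aldehyde F6.
  - Intramolecular Horner–Wadsworth–Emmons olefination (LiCl, i-Pr2NEt, MeCN, high dilution, Masamune–Roush conditions) forms C5=C6, needs no silylation of O10 and gives 27 directly.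

**2. Step 9.**
- What may go wrong: SN2 attack at the epoxide methylene next to quaternary C4 may be slow. The silyl group may migrate from O5 to the new O4 alkoxide during the long reaction time. The sequence may stall at the hemiketal.
- Fallback: the same two bonds are made from an alkyne, setting out from 6 and 10 and returning at 15.
  - i-Bu2AlH (CH2Cl2, −78 °C) reduces 6 to (2S)-4-(benzyloxy)-2-methyl-2-(triethylsilyloxy)butanal F7.
  - Seyferth–Gilbert homologation with the Ohira–Bestmann reagent (K2CO3, MeOH) gives (3S)-5-(benzyloxy)-3-methyl-3-(triethylsilyloxy)pent-1-yne F8.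
  - Its lithium acetylide (n-BuLi, BF3·OEt2, THF, −78 °C) opens 10 at C3 to give (2R,6S)-8-(benzyloxy)-1-(tert-butyldimethylsilyloxy)-2,6-dimethyl-6-(triethylsilyloxy)oct-4-yn-2-ol F9.
  - 5-endo-dig cycloisomerisation (AuCl(PPh3)/AgSbF6 cat., 4 Å MS, THF, rt) adds O4 to C1 and gives 15 without any hydrolysis or dehydration.

**3. Step 12.**
- What may go wrong: facial selectivity at C8 may be poor if the substrate bias opposes the ligand, and some insertion into the α C–Br bond may occur.
- Fallback: the stereocentre is no longer controlled in the C–C bond formation but corrected afterwards. It sets out from 17 and 18 and returns at 21.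
  - The coupling is run without ligand (CrCl2, NiCl2 cat., DMF, rt) and the C8 epimers are separated.
  - The 8R portion is 20 and follows step 13.
  - The C8 epimeric carbinol (4R,8S,10S) F10 is esterified under Mitsunobu conditions (methacrylic acid, PPh3, DIAD, toluene, 0 °C). This inverts C8 and converges on 21.

## Further compounds

F1 | step 16 | 3,4-dibromo-5-chlorofuran-2(5H)-one | O=C1OC(Cl)C(Br)=C1Br
F2 | step 16 | diethyl (3,4-dibromo-5-oxo-2,5-dihydrofuran-2-yl)phosphonate | CCOP(=O)(OCC)C1OC(=O)C(Br)=C1Br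
F3 | step 16 | C6-phosphonate carbinol (4R,8R,10S, C6 epimers) | O[C@H](C[C@](C)(O[Si](CC)(CC)CC)C1=CC[C@](C)(CO[Si](C)(C)C(C)(C)C)O1)C2=C(Br)C(=O)OC2P(=O)(OCC)OCC
F4 | step 16 | C6-phosphonate methacrylate | C=C(C)C(=O)O[C@H](C[C@](C)(O[Si](CC)(CC)CC)C1=CC[C@](C)(CO[Si](C)(C)C(C)(C)C)O1)C2=C(Br)C(=O)OC2P(=O)(OCC)OCC
F5 | step 16 | C6-phosphonate diol | C=C(C)C(=O)O[C@H](C[C@](C)(O)C1=CC[C@](C)(CO)O1)C2=C(Br)C(=O)OC2P(=O)(OCC)OCC
F6 | step 16 | C6-phosphonate C5 aldehyde | C=C(C)C(=O)O[C@H](C[C@](C)(O)C1=CC[C@](C)(C=O)O1)C2=C(Br)C(=O)OC2P(=O)(OCC)OCC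
F7 | step 9 | (2S)-4-(benzyloxy)-2-methyl-2-(triethylsilyloxy)butanal | O=C[C@@](C)(O[Si](CC)(CC)CC)CCOCc1ccccc1
F8 | step 9 | (3S)-5-(benzyloxy)-3-methyl-3-(triethylsilyloxy)pent-1-yne | C#C[C@@](C)(O[Si](CC)(CC)CC)CCOCc1ccccc1
F9 | step 9 | (2R,6S)-8-(benzyloxy)-1-(tert-butyldimethylsilyloxy)-2,6-dimethyl-6-(triethylsilyloxy)oct-4-yn-2-ol | C(c1ccccc1)OCC[C@](C)(O[Si](CC)(CC)CC)C#CC[C@@](C)(O)CO[Si](C)(C)C(C)(C)C
F10 | step 12 | C8 epimeric carbinol (4R,8S,10S) | O[C@@H](C[C@](C)(O[Si](CC)(CC)CC)C1=CC[C@](C)(CO[Si](C)(C)C(C)(C)C)O1)C2=C(Br)C(=O)OC2
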